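**Assumptions:** the β-diketone is isolated as the keto–enol tautomer drawn in the target. Commercial 2-methylprop-1-enylmagnesium bromide solution is treated as a starting material. The route is a paper proposal; nothing in it has been run.

## Retrosynthetic overview

1. Last bond: the aryl-side C=C of the curcuminoid, by boron-templated aldol condensation of aryl aldehyde 18 with p-coumaroylacetone 6.
2. Aryl ether by Pd-catalysed allylic substitution of carbonate 16 with vanillin; C4–OH by late allylic C–H hydroxylation.
3. Key disconnection: the ring–side-chain bond C6–C7. A C6 cyclohexenyl radical (from bromide 13) adds to crotonyl pyrazole 9 under a chiral Lewis acid, setting C6 and C7 in one step; a vinyl Grignard then converts the acyl pyrazole into the enone.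
4. No ring is built: both arenes come from p-cresol and the cyclohexene from 3-methylcyclohex-2-enone, whose C1 stereocentre is set by CBS reduction.

Ring numbering used below: C1 (O-aryl), C2=C3(Me), C4 (OH), C5, C6 (side chain); C7 is the side-chain CH(CH3).

## Route

**Step 1**
Reactants: 1, p-cresol
Product: 2, 4-hydroxybenzaldehyde
Conditions: O2 (1 atm), CoCl2 (cat.), NaOH, MeOH, 60 °C; aq. HCl
Reagents that add atoms: dioxygen, O=O
Why: Co-catalysed aerobic benzylic oxidation of the p-cresolate via the quinone methide, the industrial route to this aldehyde.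

**Step 2**
Reactants: 2, 4-hydroxybenzaldehyde
Product: 3, 3-bromo-4-hydroxybenzaldehyde
Conditions: Br2 (1.0 equiv), MeOH, 0 °C
Reagents that add atoms: bromine, BrBr
Why: electrophilic aromatic bromination ortho to the phenol (para blocked, CHO directs meta to itself).

**Step 3**
Reactants: 3, 3-bromo-4-hydroxybenzaldehyde
Product: 4, vanillin (4-hydroxy-3-methoxybenzaldehyde)
Conditions: NaOMe, CuCl (cat.), DMF/MeOH, 115 °C; aq. HCl
Reagents that add atoms: sodium methoxide, [Na+].[O-]C
Why: Cu-catalysed Ullmann-type methoxylation of the aryl bromide, a known vanillin process.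

**Step 4**
Reactants: 2, 4-hydroxybenzaldehyde; 5, pentane-2,4-dione
Product: 6, (5E)-6-(4-hydroxyphenyl)hex-5-ene-2,4-dione (exists as its enol)
Conditions: 5 (3 equiv), B2O3, EtOAc, 70 °C; then 2, B(OnBu)3, n-BuNH2 (cat.), 70 °C; 0.4 M HCl, 50 °C
Reagents that add atoms: none
Why: Pabon boron-templated aldol condensation; the boron chelate blocks the central carbon, excess diketone limits bis-condensation, and the E-alkene is thermodynamic.

**Step 5**
Reactants: 7, (E)-but-2-enoyl chloride; 8, 3,5-dimethyl-1H-pyrazole
Product: 9, (2E)-1-(3,5-dimethyl-1H-pyrazol-1-yl)but-2-en-1-one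
Conditions: Et3N, CH2Cl2, 0 °C to rt
Reagents that add atoms: none
Why: N-acylation, giving a two-point-binding radical acceptor whose acyl group can later be transferred to carbon.

**Step 6**
Reactants: 10, 3-methylcyclohex-2-en-1-one
Product: 11, 6-bromo-3-methylcyclohex-2-en-1-one (racemic)
Conditions: LDA, THF, −78 °C; TMSCl; then NBS, −78 to 0 °C
Reagents that add atoms: N-bromosuccinimide, O=C1CCC(=O)N1Br
Why: kinetic α′-deprotonation and bromination of the cross-conjugated silyl dienol ether places Br on C6.

**Step 7**
Reactants: 11, 6-bromo-3-methylcyclohex-2-en-1-one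
Product: 12, (1S)-6-bromo-3-methylcyclohex-2-en-1-ol (both C6 epimers)
Conditions: Me-CBS (15 mol%, of the handedness that delivers the 1S alcohol), BH3·SMe2, THF, −30 °C
Reagents that add atoms: none
Why: Corey–Bakshi–Shibata reduction with the alkenyl arm as the large group sets C1 as S by catalyst control in both enantiomers of 11; the C6 configuration does not matter because it is erased in step 9.

**Step 8**
Reactants: 12, (1S)-6-bromo-3-methylcyclohex-2-en-1-ol
Product: 13, methyl (1S)-6-bromo-3-methylcyclohex-2-en-1-yl carbonate
Conditions: ClCO2Me, pyridine, DMAP (cat.), CH2Cl2, 0 °C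
Reagents that add atoms: methyl chloroformate, COC(=O)Cl
Why: O-acylation; the carbonate protects the alcohol through the radical step and is the leaving group for step 11.

**Step 9 (key step)**
Reactants: 13, methyl (1S)-6-bromo-3-methylcyclohex-2-en-1-yl carbonate; 9, crotonyl pyrazole
Product: 14, methyl (1R,6R)-6-[(2S)-4-(3,5-dimethyl-1H-pyrazol-1-yl)-4-oxobutan-2-yl]-3-methylcyclohex-2-en-1-yl carbonate
Conditions: 9 (3 equiv), MgI2/chiral indanyl bis(oxazoline) (antipode chosen for Si-face attack at Cβ), Bu3SnH (slow addition), Et3B/O2, CH2Cl2, −78 °C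
Reagents that add atoms: none
Why: Sibi-type chiral-Lewis-acid radical conjugate addition (Giese reaction) in which both C6 epimers of 13 give the same planar C6 radical; it adds anti to the pseudoaxial C1 carbonate (C6 trans to C1–O), while the ligand-controlled Si-face attack on the chelated crotonyl unit sets C7 as S. The C1 descriptor changes from S to R only because the CIP priorities change when Br is lost.

**Step 10**
Reactants: 14; 15, 2-methylprop-1-enylmagnesium bromide
Product: 16, methyl (1R,6R)-3-methyl-6-[(2S)-6-methyl-4-oxohept-5-en-2-yl]cyclohex-2-en-1-yl carbonate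
Conditions: 15 (1.1 equiv), THF, −78 °C; aq. NH4Cl
Reagents that add atoms: none
Why: acyl substitution of the N-acyl pyrazole by the Grignard reagent via a chelated tetrahedral intermediate gives the β,β-dimethyl enone without over-addition; the carbonate is inert at −78 °C and no stereocentre is touched.

**Step 11**
Reactants: 16; 4, vanillin
Product: 17, 3-methoxy-4-{[(1R,6R)-3-methyl-6-[(2S)-6-methyl-4-oxohept-5-en-2-yl]cyclohex-2-en-1-yl]oxy}benzaldehyde
Conditions: Pd2(dba)3·CHCl3 (2.5 mol%), dppb (6 mol%), 4 (1.2 equiv), THF, 40 °C
Reagents that add atoms: none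
Why: Tsuji–Trost allylic etherification; ionisation and phenoxide attack each invert, so C1 is retained (O-aryl trans to the side chain). Attack at the secondary terminus C1 is preferred over the methyl-bearing C3, and reversible ionisation of the electron-poor aryl ether funnels material to this isomer.

**Step 12**
Reactants: 17
Product: 18, 4-{[(1R,4S,6R)-4-hydroxy-3-methyl-6-[(2S)-6-methyl-4-oxohept-5-en-2-yl]cyclohex-2-en-1-yl]oxy}-3-methoxybenzaldehyde
Conditions: SeO2 (0.5 equiv), t-BuOOH (2 equiv), CH2Cl2, 0 °C to rt
Reagents that add atoms: selenium dioxide, O=[Se]=O (reoxidised by tert-butyl hydroperoxide, CC(C)(C)OO)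
Why: Sharpless SeO2 allylic hydroxylation (ene reaction then [2,3]-shift) oxidises the ring CH2 on the more substituted alkene carbon and gives the pseudoaxial alcohol, which is trans to the equatorial C6 chain and cis to C1–O (4S), as in limonene to trans-carveol.

**Step 13**
Reactants: 18; 6, (5E)-6-(4-hydroxyphenyl)hex-5-ene-2,4-dione
Product: 19, demethoxybisabolocurcumin ether (target, enol tautomer as drawn)
Conditions: 6 (1.3 equiv), B2O3, EtOAc, 70 °C; then 18, B(OnBu)3, n-BuNH2 (cat., slow), 70 °C; 10% aq. AcOH, rt
Reagents that add atoms: none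
Why: Pabon boron-templated aldol condensation at the terminal methyl of the chelated diketone gives the E-alkene; the mild acetic acid work-up spares the allylic aryl ether, and no stereocentre is affected.

## Compound list

1 | p-cresol | Cc1ccc(O)cc1 | starting material
2 | 4-hydroxybenzaldehyde | O=Cc1ccc(O)cc1 | intermediate
3 | 3-bromo-4-hydroxybenzaldehyde | O=Cc1ccc(O)c(Br)c1 | intermediate
4 | vanillin | COc1cc(C=O)ccc1O | intermediate
5 | pentane-2,4-dione | CC(=O)CC(C)=O | starting material
6 | (5E)-6-(4-hydroxyphenyl)hex-5-ene-2,4-dione | CC(=O)CC(=O)/C=C/c1ccc(O)cc1 | intermediate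
7 | (E)-but-2-enoyl chloride | C/C=C/C(=O)Cl | starting material
8 | 3,5-dimethyl-1H-pyrazole | Cc1cc(C)[nH]n1 | starting material (template, lost in step 10)
9 | (2E)-1-(3,5-dimethyl-1H-pyrazol-1-yl)but-2-en-1-one | C/C=C/C(=O)n1nc(C)cc1C | intermediate
10 | 3-methylcyclohex-2-en-1-one | CC1=CC(=O)CCC1 | starting material
11 | 6-bromo-3-methylcyclohex-2-en-1-one (racemic) | CC1=CC(=O)C(Br)CC1 | intermediate
12 | (1S)-6-bromo-3-methylcyclohex-2-en-1-ol (C6 epimers) | O[C@H]1C=C(C)CCC1Br | intermediate
13 | methyl (1S)-6-bromo-3-methylcyclohex-2-en-1-yl carbonate | COC(=O)O[C@H]1C=C(C)CCC1Br | intermediate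
14 | methyl (1R,6R)-6-[(2S)-4-(3,5-dimethyl-1H-pyrazol-1-yl)-4-oxobutan-2-yl]-3-methylcyclohex-2-en-1-yl carbonate | COC(=O)O[C@H]1C=C(C)CC[C@@H]1[C@@H](C)CC(=O)n1nc(C)cc1C | intermediate
15 | 2-methylprop-1-enylmagnesium bromide | CC(C)=C[Mg]Br | starting material
16 | methyl (1R,6R)-3-methyl-6-[(2S)-6-methyl-4-oxohept-5-en-2-yl]cyclohex-2-en-1-yl carbonate | COC(=O)O[C@H]1C=C(C)CC[C@@H]1[C@@H](C)CC(=O)C=C(C)C | intermediate
17 | 3-methoxy-4-{[(1R,6R)-3-methyl-6-[(2S)-6-methyl-4-oxohept-5-en-2-yl]cyclohex-2-en-1-yl]oxy}benzaldehyde | COc1cc(C=O)ccc1O[C@H]1C=C(C)CC[C@@H]1[C@@H](C)CC(=O)C=C(C)C | intermediate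
18 | 4-{[(1R,4S,6R)-4-hydroxy-3-methyl-6-[(2S)-6-methyl-4-oxohept-5-en-2-yl]cyclohex-2-en-1-yl]oxy}-3-methoxybenzaldehyde | COc1cc(C=O)ccc1O[C@H]1C=C(C)[C@@H](O)C[C@@H]1[C@@H](C)CC(=O)C=C(C)C | intermediate
19 | demethoxybisabolocurcumin ether | COc1cc(/C=C/C(O)=C/C(=O)/C=C/c2ccc(O)cc2)ccc1O[C@H]1C=C(C)[C@@H](O)C[C@@H]1[C@@H](C)CC(=O)C=C(C)C | target

## Step count and risks

Total steps: 13. Longest linear sequence: 8 (steps 6 to 13, from 3-methylcyclohex-2-en-1-one).

Steps most likely to fail:

1. **Step 9 (radical conjugate addition).** The anti selectivity at C6 may be only moderate, the ligand-controlled C7 selectivity is untested with a chiral functionalised radical, and premature reduction of the radical competes. Fallback: make the C6–C7 unit by a polar sequence instead. Use an organocatalytic asymmetric Diels–Alder of (E)-3-methylbuta-1,3-dienyl acetate with acrolein, aldol condensation with mesityl oxide, and Cu-catalysed asymmetric conjugate methylation for C7. The resulting cis-alcohol is then etherified with vanillin by Mitsunobu inversion.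

2. **Step 12 (late SeO2 hydroxylation).** Yield and chemoselectivity are uncertain next to the aryl aldehyde, the side-chain enone and the allylic ether, and over-oxidation to the enone is possible. Fallback: bring the C4 oxygen in at the start. γ-Oxygenate 3-methylcyclohex-2-enone through its dienol silyl ether, protect as the silyl ether, carry it through steps 6 to 11, and finish with desilylation rather than C–H oxidation.

3. **Step 11 (Pd allylic etherification).** Palladium must ionise the carbonate from the face carrying the adjacent C6 side chain, so ionisation may be slow, and elimination to a diene or attack at C3 could intrude. Fallback: form the aryl–O bond instead of the allyl–O bond. Cleave the carbonate to the C1 alcohol and couple it with vanillin triflate by Pd/biarylphosphine C–O cross-coupling, which leaves C1 untouched.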